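**Retrosynthetic overview**
1. 7 ⇒ 5 + CO + 6. Both ketone C–C bonds (C3–CO and CO–Ar) are cut at once by a three-component carbonylative Suzuki–Miyaura coupling. This is the bold key step, and it replaces aldol or alkyne cyclisation onto a pre-made aryl ketone.
2. 5 ⇒ 3. The enol-ether C3=C4 bond comes from O-phosphorylation of a lactone enolate, so the lactone carbonyl carbon serves as a vinyl electrophile.
3. 3 ⇒ 1 + CH2O, by arene hydroxymethylation and lactonisation.
4. Ring order: both benzene rings are bought. The pyran ring is the only ring formed (step 1, as the lactone), and it is never reopened.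

Assumption: the SMILES has no stereocentre and no free stereogenic double bond (the ring alkene is geometrically fixed). The target is therefore achiral and no enantioselective step is needed.

**Step 1**
Reactants: 1 3,4-dimethoxyphenylacetic acid (homoveratric acid)
Product: 3 6,7-dimethoxyisochroman-3-one, via 2-[2-(hydroxymethyl)-4,5-dimethoxyphenyl]acetic acid 2 (not isolated)
Conditions: 37% aq. CH2O, conc. HCl, AcOH, 90 °C, 1 h
Reagents that add atoms: formaldehyde, C=O
Why: Acid-promoted hydroxymethylation (Blanc/Lederer–Manasse-type electrophilic aromatic substitution) occurs at C6, para to the 3-OMe and the only unhindered activated site, and the benzylic alcohol 2 lies next to the CH2CO2H arm and lactonises at once to the six-membered ring; no stereocentre is formed.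

**Step 2**
Reactants: 3 6,7-dimethoxyisochroman-3-one
Product: 5 6,7-dimethoxy-1H-isochromen-3-yl diphenyl phosphate, via potassium 6,7-dimethoxy-1H-isochromen-3-olate 4 (not isolated)
Conditions: KHMDS (1.2 equiv) added to 3 + (PhO)2P(O)Cl (1.3 equiv), THF–DMPU, −78 °C; Et3N-deactivated SiO2
Reagents that add atoms: diphenyl chlorophosphate, O=P(Cl)(Oc1ccccc1)Oc1ccccc1
Why: KHMDS cleanly removes the doubly activated (benzylic and α-acyl) C4–H, and the hard P(V) chloride traps enolate 4 on oxygen (enolate O-phosphorylation to a cyclic ketene acetal phosphate) before self-Claisen condensation, which fixes C3=C4 in conjugation with the arene; no stereocentre is formed.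

**Step 3**
Reactants: 5 6,7-dimethoxy-1H-isochromen-3-yl diphenyl phosphate; 6 (2,4-dimethoxyphenyl)boronic acid (1.5 equiv)
Product: 7 (2,4-dimethoxyphenyl)(6,7-dimethoxy-1H-isochromen-3-yl)methanone (target)
Conditions: CO (1 atm), PdCl2(dppf) (5 mol %), K2CO3 (3 equiv), degassed anisole, 80 °C
Reagents that add atoms: carbon monoxide, [C-]#[O+]
Why: Proposed new method: carbonylative Suzuki–Miyaura coupling on a lactone-derived ketene acetal phosphate, in which Pd(0) inserts into the oxygen-activated C3–OP bond, CO inserts into the electron-rich α-alkoxyvinyl–Pd bond faster than the ortho-substituted boronate can transmetalate, and transmetalation then reductive elimination from the acyl–Pd species releases the aryl ketone, the closest known reaction types being carbonylative Suzuki coupling of vinyl/aryl triflates and the Pd-catalysed alkoxycarbonylation and Suzuki/Stille couplings of ketene acetal phosphates; no stereocentre is formed.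

**Compound list**
1 | 3,4-dimethoxyphenylacetic acid (homoveratric acid) | COc1ccc(CC(=O)O)cc1OC | starting material
2 | 2-[2-(hydroxymethyl)-4,5-dimethoxyphenyl]acetic acid (not isolated) | COc1cc(CO)c(CC(=O)O)cc1OC | intermediate
3 | 6,7-dimethoxyisochroman-3-one | COc1cc2c(cc1OC)COC(=O)C2 | intermediate
4 | potassium 6,7-dimethoxy-1H-isochromen-3-olate (not isolated) | COc1cc2c(cc1OC)COC([O-])=C2.[K+] | intermediate
5 | 6,7-dimethoxy-1H-isochromen-3-yl diphenyl phosphate | COc1cc2c(cc1OC)COC(OP(=O)(Oc1ccccc1)Oc1ccccc1)=C2 | intermediate
6 | (2,4-dimethoxyphenyl)boronic acid | COc1ccc(B(O)O)c(OC)c1 | starting material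
7 | (2,4-dimethoxyphenyl)(6,7-dimethoxy-1H-isochromen-3-yl)methanone, achiral | COc1ccc(C(=O)C2=Cc3cc(OC)c(OC)cc3CO2)c(OC)c1 | target

**Total step count:** 3. **Longest linear sequence:** 3 (1 → 3 → 5 → 7; 6 is bought).

**Steps most likely to fail, with fallbacks**

Step 3 carries the highest risk. Oxidative addition may be slow under CO, direct non-carbonylative coupling may compete, and 6 may protodeboronate. The fallback sets out from 5 and comes back at 7, and it drops CO altogether by inverting the polarity at C3. Compound 5 is stannylated with hexamethylditin, Pd(PPh3)4 and LiCl in refluxing THF to give (6,7-dimethoxy-1H-isochromen-3-yl)trimethylstannane F1. A Stille acylation of this vinylstannane with commercial 2,4-dimethoxybenzoyl chloride (Pd2(dba)3, tri(2-furyl)phosphine, toluene, 60 °C) then gives 7.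

Step 2 comes next. Phosphate 5 may be acid-labile, and the enolate may self-condense. The fallback sets out from 3 and comes back at 7, bypassing 5 through an anomeric sulfone carbanion.
- DIBAL-H (CH2Cl2, −78 °C) reduces 3 to 6,7-dimethoxyisochroman-3-ol F2 (racemic lactol).
- Benzenesulfinic acid with CaCl2 in CH2Cl2 converts the lactol into 6,7-dimethoxy-3-(phenylsulfonyl)isochroman F3 (racemic).
- n-BuLi (THF, −78 °C) deprotonates C3, and the anion is added to 2,4-dimethoxybenzoyl chloride to give (2,4-dimethoxyphenyl)[6,7-dimethoxy-3-(phenylsulfonyl)isochroman-3-yl]methanone F4 (racemic).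
- DBU at room temperature eliminates sulfinate across C3–C4 and delivers 7.

Step 1 carries the lowest risk. Over-alkylation to diarylmethanes or bis-chloromethylation could occur. The fallback sets out from 1 and comes back at 3, and it installs the C1 carbon at the aldehyde oxidation state in separate operations.
- Fischer esterification (MeOH, cat. H2SO4, reflux) gives methyl 2-(3,4-dimethoxyphenyl)acetate F5.
- Rieche formylation (Cl2CHOMe, SnCl4, CH2Cl2, 0 °C) gives methyl 2-(2-formyl-4,5-dimethoxyphenyl)acetate F6.
- NaBH4 (MeOH, 0 °C) gives methyl 2-[2-(hydroxymethyl)-4,5-dimethoxyphenyl]acetate F7.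
- On treatment with cat. TsOH in toluene this hydroxy ester lactonises to 3.

**Further compounds**
F1 | step 3 | (6,7-dimethoxy-1H-isochromen-3-yl)trimethylstannane | COc1cc2c(cc1OC)COC([Sn](C)(C)C)=C2
F2 | step 2 | 6,7-dimethoxyisochroman-3-ol (racemic) | COc1cc2c(cc1OC)COC(O)C2
F3 | step 2 | 6,7-dimethoxy-3-(phenylsulfonyl)isochroman (racemic) | COc1cc2c(cc1OC)COC(S(=O)(=O)c1ccccc1)C2
F4 | step 2 | (2,4-dimethoxyphenyl)[6,7-dimethoxy-3-(phenylsulfonyl)isochroman-3-yl]methanone (racemic) | COc1ccc(C(=O)C2(S(=O)(=O)c3ccccc3)Cc3cc(OC)c(OC)cc3CO2)c(OC)c1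
F5 | step 1 | methyl 2-(3,4-dimethoxyphenyl)acetate | COC(=O)Cc1ccc(OC)c(OC)c1
F6 | step 1 | methyl 2-(2-formyl-4,5-dimethoxyphenyl)acetate | COC(=O)Cc1cc(OC)c(OC)cc1C=O
F7 | step 1 | methyl 2-[2-(hydroxymethyl)-4,5-dimethoxyphenyl]acetate | COC(=O)Cc1cc(OC)c(OC)cc1CO
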